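**Retrosynthetic overview** (tetralin locants: C1 = ring CH(CH3), C4 = ring CH carrying the side chain, C4a/C8a = ring-fusion carbons)
1. The benzene ring is bought (methyl 2,3-dihydroxybenzoate). The saturated ring is the only ring built, closed late by ring-closing metathesis at C2=C3 and then hydrogenated.
2. The C8a–C1 bond and the ring-methyl centre come from an aromatic Claisen rearrangement with chirality transfer from an enantioenriched aryl pent-3-en-2-yl ether.
3. Key disconnection, C4–C4a: the racemic α-bromo amide of (S)-citronellic acid acts as an enolonium (α-acyl cation) equivalent and is joined to an arylzinc in a stereoconvergent nickel coupling. The amide carbon then becomes ring carbon C3.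
4. (S)-Citronellic acid supplies the side-chain methyl centre next to the ring and the whole side chain. Its prenyl end gives the CH(CH3)CH2OH terminus by SeO2 oxidation and iridium asymmetric hydrogenation.

Assumption: the four compounds marked starting material are bought as such ((S)-citronellic acid in high ee), and the ligand enantiomers in steps 3, 7 and 12 are named by the configuration they must deliver, to be confirmed on first use.

**Step 1**
Reactants: 1 methyl 2,3-dihydroxybenzoate
Product: 2 methyl 5-bromo-2,3-dihydroxybenzoate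
Conditions: NBS (1.0 equiv), MeCN, 0 °C
Reagents that add atoms: N-bromosuccinimide, O=C1CCC(=O)N1Br
Why: Electrophilic aromatic bromination goes to C5 because it is para to the 2-hydroxyl and meta to the ester, whereas C4 and C6 are deactivated by being para and ortho to the ester.

**Step 2**
Reactants: 3 (E)-pent-3-en-2-ol (racemic)
Product: 4 methyl (E)-pent-3-en-2-yl carbonate (racemic)
Conditions: NaH, THF, 0 °C; ClCO2Me
Reagents that add atoms: methyl chloroformate, COC(=O)Cl
Why: Acylation of the sodium alkoxide by the chloroformate (carbonate formation) gives the ionisable leaving group needed for π-allyl chemistry; the stereocentre is deliberately left racemic.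

**Step 3**
Reactants: 2 methyl 5-bromo-2,3-dihydroxybenzoate; 4 methyl (E)-pent-3-en-2-yl carbonate (racemic)
Product: 5 methyl 5-bromo-2-hydroxy-3-{[(2S,3E)-pent-3-en-2-yl]oxy}benzoate
Conditions: Pd2(dba)3·CHCl3 (1 mol%), DACH-phenyl Trost ligand (3 mol%, enantiomer giving the S ether), CH2Cl2, rt
Reagents that add atoms: none
Why: Trost asymmetric allylic etherification (Tsuji–Trost reaction): both enantiomers of 4 ionise to the same symmetric 1,3-dimethyl-π-allyl palladium complex, and the chiral ligand steers the free 3-hydroxyl (the 2-hydroxyl is tied up in a hydrogen bond to the ester) onto one allyl terminus, which sets the S ether centre and keeps the E alkene.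

**Step 4**
Reactants: 5 methyl 5-bromo-2-hydroxy-3-{[(2S,3E)-pent-3-en-2-yl]oxy}benzoate
Product: 6 methyl 5-bromo-2-methoxy-3-{[(2S,3E)-pent-3-en-2-yl]oxy}benzoate
Conditions: MeI, K2CO3, DMF, 40 °C
Reagents that add atoms: iodomethane, CI
Why: Williamson O-methylation of the remaining chelated salicylate hydroxyl installs the aryl methyl ether found in the target without touching the allylic ether.

**Step 5**
Reactants: 7 (3S)-3,7-dimethyloct-6-enoic acid ((S)-citronellic acid); 8 indoline (2,3-dihydro-1H-indole)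
Product: 9 (3S)-1-(2,3-dihydro-1H-indol-1-yl)-3,7-dimethyloct-6-en-1-one
Conditions: DCC, DMAP (cat.), CH2Cl2, 0 °C to rt
Reagents that add atoms: none
Why: Carbodiimide (Steglich-type) amide coupling gives the anilide-type amide that suits both the nickel coupling and the later partial reduction, and leaves the C3 centre untouched.

**Step 6**
Reactants: 9 (3S)-1-(2,3-dihydro-1H-indol-1-yl)-3,7-dimethyloct-6-en-1-one
Product: 10 (3S)-2-bromo-1-(2,3-dihydro-1H-indol-1-yl)-3,7-dimethyloct-6-en-1-one (2RS mixture)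
Conditions: LiN(i-Pr)2, THF, −78 °C; BrCl2C–CCl2Br
Reagents that add atoms: 1,2-dibromo-1,1,2,2-tetrachloroethane, BrC(Cl)(Cl)C(Cl)(Cl)Br
Why: Amide enolate bromination with a positive-bromine donor is much faster at −78 °C than attack on the trisubstituted alkene and turns the α-carbon into an enolonium equivalent; the new C2 centre forms as a mixture that does not matter because the next step is stereoconvergent.

**Step 7 (key step)**
Reactants: 6 methyl 5-bromo-2-methoxy-3-{[(2S,3E)-pent-3-en-2-yl]oxy}benzoate; 10 (3S)-2-bromo-1-(2,3-dihydro-1H-indol-1-yl)-3,7-dimethyloct-6-en-1-one (2RS mixture)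
Product: 12 methyl 5-[(2S,3S)-1-(2,3-dihydro-1H-indol-1-yl)-3,7-dimethyl-1-oxooct-6-en-2-yl]-2-methoxy-3-{[(2S,3E)-pent-3-en-2-yl]oxy}benzoate, via arylzinc chloride 11 (not isolated)
Conditions: 6, Mg, LiCl, ZnCl2, THF, 25 °C; then 10, NiCl2·glyme (10 mol%), i-Pr-pybox (13 mol%, enantiomer giving the 2S amide), DMI/THF, −20 °C
Reagents that add atoms: none
Why: Stereoconvergent nickel-catalysed Negishi α-arylation of a racemic α-bromo amide (Fu-type coupling, here extended to an arylzinc and a β-branched amide): the α-bromo amide serves as an enolonium (α-acyl cation) equivalent, both C2 epimers collapse to the same planar α-amido radical, and the chiral nickel–pybox aryl complex captures it on one face, so catalyst control sets the 2S centre beside the fixed 3S centre while joining an enolate α-carbon and an arene carbon that are both nucleophilic in their normal polarity.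

**Step 8**
Reactants: 12 methyl 5-[(2S,3S)-1-(2,3-dihydro-1H-indol-1-yl)-3,7-dimethyl-1-oxooct-6-en-2-yl]-2-methoxy-3-{[(2S,3E)-pent-3-en-2-yl]oxy}benzoate
Product: 14 methyl 5-[(3S,4S)-4,8-dimethylnona-1,7-dien-3-yl]-2-methoxy-3-{[(2S,3E)-pent-3-en-2-yl]oxy}benzoate, via α-aryl aldehyde 13 (not isolated)
Conditions: Cp2Zr(H)Cl, THF, rt, 20 min; SiO2 plug (removes indoline); then Zn, CH2Br2, TiCl4, THF/CH2Cl2, 0 °C
Reagents that add atoms: dibromomethane, BrCBr
Why: Georg partial reduction of the tertiary amide with Cp2Zr(H)Cl stops at the aldehyde and spares the aryl ester, and the non-basic Takai–Lombardo methylenation converts the epimerisable α-aryl aldehyde at once into the vinyl group, so the benzylic centre set in step 7 is kept.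

**Step 9**
Reactants: 14 methyl 5-[(3S,4S)-4,8-dimethylnona-1,7-dien-3-yl]-2-methoxy-3-{[(2S,3E)-pent-3-en-2-yl]oxy}benzoate
Product: 15 methyl 5-[(3S,4S,7E)-9-hydroxy-4,8-dimethylnona-1,7-dien-3-yl]-2-methoxy-3-{[(2S,3E)-pent-3-en-2-yl]oxy}benzoate
Conditions: SeO2 (0.3 equiv), t-BuOOH, salicylic acid (cat.), CH2Cl2, rt
Reagents that add atoms: tert-butyl hydroperoxide, CC(C)(C)OO
Why: Sharpless catalytic SeO2 allylic oxidation (ene reaction then [2,3]-sigmatropic shift) is fastest at the most electron-rich trisubstituted alkene and selective for its E methyl group, giving the E primary allylic alcohol while the phenol is still masked as its ether.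

**Step 10**
Reactants: 15 methyl 5-[(3S,4S,7E)-9-hydroxy-4,8-dimethylnona-1,7-dien-3-yl]-2-methoxy-3-{[(2S,3E)-pent-3-en-2-yl]oxy}benzoate
Product: 16 methyl 3-hydroxy-5-[(3S,4S,7E)-9-hydroxy-4,8-dimethylnona-1,7-dien-3-yl]-2-methoxy-4-[(2R,3E)-pent-3-en-2-yl]benzoate
Conditions: Eu(fod)3 (10 mol%), CHCl3, 60 °C
Reagents that add atoms: none
Why: Aromatic Claisen rearrangement under Eu(fod)3 catalysis: the allyl group can only end up on the one free ortho carbon and passes through a chair transition state with the methyl group equatorial, so the S C–O centre is transferred suprafacially into the R benzylic centre (1,3-chirality transfer) with an E alkene.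

**Step 11**
Reactants: 16 methyl 3-hydroxy-5-[(3S,4S,7E)-9-hydroxy-4,8-dimethylnona-1,7-dien-3-yl]-2-methoxy-4-[(2R,3E)-pent-3-en-2-yl]benzoate
Product: 17 methyl (5R,8R)-4-hydroxy-8-[(2S,5E)-7-hydroxy-6-methylhept-5-en-2-yl]-3-methoxy-5-methyl-5,8-dihydronaphthalene-2-carboxylate
Conditions: second-generation Grubbs catalyst RuCl2(=CHPh)(H2IMes)(PCy3) (5 mol%), CH2Cl2, 40 °C
Reagents that add atoms: none
Why: Ring-closing metathesis between the vinyl group and the neighbouring propenyl arm is held in place by the ortho-disubstituted arene and closes the six-membered ring with loss of propene much faster than the hindered trisubstituted allylic-alcohol alkene can react; no stereocentre is touched (the C8 descriptor reads R here only because the ring alkene outranks the side chain).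

**Step 12**
Reactants: 17 methyl (5R,8R)-4-hydroxy-8-[(2S,5E)-7-hydroxy-6-methylhept-5-en-2-yl]-3-methoxy-5-methyl-5,8-dihydronaphthalene-2-carboxylate
Product: 18 methyl (5R,8S)-4-hydroxy-8-[(2S,6S)-7-hydroxy-6-methylheptan-2-yl]-3-methoxy-5-methyl-5,6,7,8-tetrahydronaphthalene-2-carboxylate
Conditions: [Ir(cod)(L*)]BArF (2 mol%; L* = Pfaltz pyridine–phosphinite, enantiomer giving the 6S side-chain centre), H2 (50 bar), CH2Cl2, rt
Reagents that add atoms: none
Why: Iridium-catalysed asymmetric hydrogenation with a chiral N,P ligand (Pfaltz-type) adds H2 to one face of the E trisubstituted allylic alcohol under catalyst control to set the S methyl centre, and the same catalyst saturates the cis ring alkene, which creates no stereocentre.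

**Compound list**
1 | methyl 2,3-dihydroxybenzoate | COC(=O)c1cccc(O)c1O | starting material
2 | methyl 5-bromo-2,3-dihydroxybenzoate | COC(=O)c1cc(Br)cc(O)c1O | intermediate
3 | (E)-pent-3-en-2-ol (racemic) | CC(O)/C=C/C | starting material
4 | methyl (E)-pent-3-en-2-yl carbonate (racemic) | COC(=O)OC(C)/C=C/C | intermediate
5 | methyl 5-bromo-2-hydroxy-3-{[(2S,3E)-pent-3-en-2-yl]oxy}benzoate | COC(=O)c1cc(Br)cc(O[C@@H](C)/C=C/C)c1O | intermediate
6 | methyl 5-bromo-2-methoxy-3-{[(2S,3E)-pent-3-en-2-yl]oxy}benzoate | COC(=O)c1cc(Br)cc(O[C@@H](C)/C=C/C)c1OC | intermediate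
7 | (3S)-3,7-dimethyloct-6-enoic acid ((S)-citronellic acid) | OC(=O)C[C@@H](C)CCC=C(C)C | starting material
8 | indoline (2,3-dihydro-1H-indole) | C1Cc2ccccc2N1 | starting material
9 | (3S)-1-(2,3-dihydro-1H-indol-1-yl)-3,7-dimethyloct-6-en-1-one | O=C(C[C@@H](C)CCC=C(C)C)N1CCc2ccccc21 | intermediate
10 | (3S)-2-bromo-1-(2,3-dihydro-1H-indol-1-yl)-3,7-dimethyloct-6-en-1-one (2RS mixture) | O=C(C(Br)[C@@H](C)CCC=C(C)C)N1CCc2ccccc21 | intermediate
11 | chlorido{4-methoxy-3-(methoxycarbonyl)-5-[(2S,3E)-pent-3-en-2-yloxy]phenyl}zinc (arylzinc chloride) | COC(=O)c1cc([Zn]Cl)cc(O[C@@H](C)/C=C/C)c1OC | intermediate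
12 | methyl 5-[(2S,3S)-1-(2,3-dihydro-1H-indol-1-yl)-3,7-dimethyl-1-oxooct-6-en-2-yl]-2-methoxy-3-{[(2S,3E)-pent-3-en-2-yl]oxy}benzoate | O=C(N1CCc2ccccc21)[C@H](c1cc(C(=O)OC)c(OC)c(O[C@@H](C)/C=C/C)c1)[C@@H](C)CCC=C(C)C | intermediate
13 | methyl 5-[(2S,3S)-3,7-dimethyl-1-oxooct-6-en-2-yl]-2-methoxy-3-{[(2S,3E)-pent-3-en-2-yl]oxy}benzoate (α-aryl aldehyde) | O=C[C@H](c1cc(C(=O)OC)c(OC)c(O[C@@H](C)/C=C/C)c1)[C@@H](C)CCC=C(C)C | intermediate
14 | methyl 5-[(3S,4S)-4,8-dimethylnona-1,7-dien-3-yl]-2-methoxy-3-{[(2S,3E)-pent-3-en-2-yl]oxy}benzoate | C=C[C@H](c1cc(C(=O)OC)c(OC)c(O[C@@H](C)/C=C/C)c1)[C@@H](C)CCC=C(C)C | intermediate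
15 | methyl 5-[(3S,4S,7E)-9-hydroxy-4,8-dimethylnona-1,7-dien-3-yl]-2-methoxy-3-{[(2S,3E)-pent-3-en-2-yl]oxy}benzoate | C=C[C@H](c1cc(C(=O)OC)c(OC)c(O[C@@H](C)/C=C/C)c1)[C@@H](C)CC/C=C(\C)CO | intermediate
16 | methyl 3-hydroxy-5-[(3S,4S,7E)-9-hydroxy-4,8-dimethylnona-1,7-dien-3-yl]-2-methoxy-4-[(2R,3E)-pent-3-en-2-yl]benzoate | C=C[C@H](c1cc(C(=O)OC)c(OC)c(O)c1[C@H](C)/C=C/C)[C@@H](C)CC/C=C(\C)CO | intermediate
17 | methyl (5R,8R)-4-hydroxy-8-[(2S,5E)-7-hydroxy-6-methylhept-5-en-2-yl]-3-methoxy-5-methyl-5,8-dihydronaphthalene-2-carboxylate | COC(=O)c1cc2c(c(O)c1OC)[C@H](C)C=C[C@H]2[C@@H](C)CC/C=C(\C)CO | intermediate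
18 | methyl (5R,8S)-4-hydroxy-8-[(2S,6S)-7-hydroxy-6-methylheptan-2-yl]-3-methoxy-5-methyl-5,6,7,8-tetrahydronaphthalene-2-carboxylate | COC(=O)c1cc2c(c(O)c1OC)[C@H](C)CC[C@H]2[C@@H](C)CCC[C@H](C)CO | target

**Step count.** Total: 12 steps. Longest linear sequence: 9 steps (1 → 2 → 5 → 6 → 12 → 14 → 15 → 16 → 17 → 18).

**Steps most likely to fail, with fallbacks**

The nickel coupling of step 7 is the largest risk. The α-amido radical is β-branched, the catalyst has to override the neighbouring 3S centre, the arylzinc/amide pairing is an extrapolation from the ketone, nitrile and boron variants, and zerovalent nickel could attack the allyl aryl ether. The fallback reverses the polarity of the arene instead of the carbonyl partner and sets out from 6. Mg/LiCl, then B(OMe)3 and aqueous HCl, give [4-methoxy-3-(methoxycarbonyl)-5-{[(2S,3E)-pent-3-en-2-yl]oxy}phenyl]boronic acid F1. MesI(OAc)2 with BF3·OEt2, then NaOTf, converts it into [4-methoxy-3-(methoxycarbonyl)-5-{[(2S,3E)-pent-3-en-2-yl]oxy}phenyl](2,4,6-trimethylphenyl)iodonium trifluoromethanesulfonate F2. F2 then arylates commercial (S)-citronellal through its enamine (CuBr 10 mol%, chiral imidazolidinone salt 10 mol%, NaHCO3, toluene/Et2O, rt; MacMillan α-arylation with an aryl cation equivalent). The route is rejoined at aldehyde 13, which is methylenated as in step 8, and steps 5 and 6 are no longer needed.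

The asymmetric etherification of step 3 may give only moderate ee with the acyclic 1,3-dimethylallyl system, or may alkylate the wrong oxygen of the catechol. The fallback sets out from 3 and 2. Immobilised Candida antarctica lipase B with vinyl acetate acylates one enantiomer of 3 to give (2R,3E)-pent-3-en-2-yl acetate F3. K2CO3/MeOH frees (2R,3E)-pent-3-en-2-ol F4. Mitsunobu etherification of 2 with F4 (PPh3, DIAD, THF, 0 °C) inverts the carbinol centre and returns to the route at 5.

The allylic oxidation of step 9 must pick one of three alkenes and can over-oxidise to the enal. The fallback sets out from 14. mCPBA (1.0 equiv, NaHCO3, CH2Cl2, −20 °C) epoxidises only the trisubstituted alkene, giving methyl 5-[(3S,4S)-6-(3,3-dimethyloxiran-2-yl)-4-methylhex-1-en-3-yl]-2-methoxy-3-{[(2S,3E)-pent-3-en-2-yl]oxy}benzoate F5. Et2Al(TMP) (toluene, 0 °C) isomerises the epoxide to the secondary allylic alcohol methyl 5-[(3S,4S)-7-hydroxy-4,8-dimethylnona-1,8-dien-3-yl]-2-methoxy-3-{[(2S,3E)-pent-3-en-2-yl]oxy}benzoate F6. Ph3SiOReO3-catalysed 1,3-transposition, with N,O-bis(trimethylsilyl)acetamide trapping the primary alcohol and a mild acid work-up, returns to the route at 15.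

**Further compounds**
F1 | step 7 | [4-methoxy-3-(methoxycarbonyl)-5-{[(2S,3E)-pent-3-en-2-yl]oxy}phenyl]boronic acid | COC(=O)c1cc(B(O)O)cc(O[C@@H](C)/C=C/C)c1OC
F2 | step 7 | [4-methoxy-3-(methoxycarbonyl)-5-{[(2S,3E)-pent-3-en-2-yl]oxy}phenyl](2,4,6-trimethylphenyl)iodonium trifluoromethanesulfonate | COC(=O)c1cc([I+]c2c(C)cc(C)cc2C)cc(O[C@@H](C)/C=C/C)c1OC.[O-]S(=O)(=O)C(F)(F)F
F3 | step 3 | (2R,3E)-pent-3-en-2-yl acetate | CC(=O)O[C@H](C)/C=C/C
F4 | step 3 | (2R,3E)-pent-3-en-2-ol | O[C@H](C)/C=C/C
F5 | step 9 | methyl 5-[(3S,4S)-6-(3,3-dimethyloxiran-2-yl)-4-methylhex-1-en-3-yl]-2-methoxy-3-{[(2S,3E)-pent-3-en-2-yl]oxy}benzoate (epoxide epimers) | C=C[C@H](c1cc(C(=O)OC)c(OC)c(O[C@@H](C)/C=C/C)c1)[C@@H](C)CCC1OC1(C)C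
F6 | step 9 | methyl 5-[(3S,4S)-7-hydroxy-4,8-dimethylnona-1,8-dien-3-yl]-2-methoxy-3-{[(2S,3E)-pent-3-en-2-yl]oxy}benzoate (C7 epimers) | C=C[C@H](c1cc(C(=O)OC)c(OC)c(O[C@@H](C)/C=C/C)c1)[C@@H](C)CCC(O)C(C)=C
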